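The numbers in the tables were generated by integration from invented constants; noise was put on by code.

Follow the partner, not the clock.

| setting | alpha | zeta | flask |
|---|---|---|---|
| starting material | 0.25 M | 0.25 M | 0.25 M |
| partner | 0.45 M | 0.68 M | 0.450 M |
| second substrate | 0.25 M (in portions, 4) | 0.25 M (in portions, 4) | 0.250 M (in portions, 4) |
| third substrate | 0.25 M | 0.25 M | 0.250 M |
| remark | the very flask that is asked about, followed so far; portions every 12 min | run made earlier; portions every 12 min | the portions of second substrate follow each other after 12 min, the first at the start |
| time |  |  | 25 h |

- alpha (time / h: target / %, starting material / %): 0.667: 38, 62; 1.00: 38, 60; 2.00: 41, 58; 4.00: 43, 57; 8.00: 41, 59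
- zeta (time / h: target / %, starting material / %): 1.33: 55, 45; 2.50: 54, 41; 5.00: 57, 42; 10.0: 56, 45; 20.0: 55, 44

(each reading ± 1.5 percentage points)

- the reaction counts as stopped when no species that holds the starting material changes by six tenths of a point or more over the second half of the time

- the state of affairs at 25 h: stopped, and by what, or still going (the partner has run out first / it is still moving / all of the starting material has reacted)
- how much target there is at 25 h, in percent of the starting material charged

The flask repeats the alpha run, so I asked why alpha stood still. Its last 3 readings averaged 58.0% starting material. That meant 0.105 M of target, and at one partner each this was less than the 0.45 M of partner charged. Yet alpha stayed flat. So I supposed a second route, with a rate proportional to partner.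

Partner then had two rates: use on starting material, proportional to partner times A, the starting-material concentration, and loss elsewhere, proportional to partner. Their ratio, a selectivity factor, is A/Λ, where Λ is the A at which they are equal. Partner and time drop out. Summed until the charge is used:

partner charge = target made + Λ ln(A charged / A left).

Alpha gave Λ = 0.633 M. Zeta's last 3 readings averaged 43.7% and gave 0.651 M, close to alpha's. Their mean, 0.642 M, became my loss constant. For the flask I expected 42.0% target.

The forecast said: the partner has run out first, with 41% target, reasoning that “a limiting reagent is exhausted, not a slow reaction”.

The simulation gave: the partner has run out first, with 41.8% target.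

    starting material + partner → target (k = 0.0550 L mol⁻¹ min⁻¹)
    second substrate + partner → second product (k = 0.00240 L mol⁻¹ min⁻¹)
    third substrate + partner → third product (k = 0.0120 L mol⁻¹ min⁻¹)
    partner → decomposed reagent (k = 0.0320 min⁻¹)

At 25.0 h the flask held 0% of its partner, and its end gave Λ = 0.639 M. A neighbouring flask was charged with 1.1 M of partner. For this neighbour I first took A left as exp(−charge/Λ), which was 18.0%. Putting the target this implied back into the budget gave 75.2% target. The simulated neighbour held 76.1% target and 23.9% starting material at 25.0 h.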